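Ring B, the 4-acyloxy-2-methoxy-6-pentylbenzoic acid half, is disconnected into dibenzyl malonate and (E)-non-3-en-2-one. The key step exploits the resorcylate pattern of ring B: C1 carries the carboxyl, C2 and C4 carry oxygen, C6 carries the pentyl chain. A single Michael–Claisen operation forms C1–C6 and C2–C3, closes the six-membered ring and places all four substituents, giving the benzyl 2,4-dioxocyclohexanecarboxylate one dehydrogenation below the arene. Its precursors are the two commercial partners, the malonate supplying C1, C2 and the benzyl ester. Aromatization, acylation of the unchelated 4-OH with an O-benzyl ring A acid made from olivetol, methylation of the chelated 2-OH and one hydrogenolysis complete the depside.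

Key step: step 1

Remark: 3 and 4 are racemic and 4 is drawn as its triketo tautomer although it should exist largely as an enol; these stereocentres vanish in step 2, and the target has none.

Step 1
Reactants: 1 (E)-non-3-en-2-one; 2 dibenzyl malonate
Product: 4 racemic benzyl 2,4-dioxo-6-pentylcyclohexane-1-carboxylate, via dibenzyl 2-(2-oxononan-4-yl)malonate 3 (not isolated)
Conditions: NaH (1.1 equiv), BnOH (0.1 equiv), THF, 0 °C; 2, then 1; reflux; then 1 M HCl, 0 °C
Reagents that add atoms: none
Why: Tandem Michael addition–intramolecular Claisen (Dieckmann-like) condensation, the classical malonate–enone annulation to 6-alkyl-2,4-dioxocyclohexanecarboxylates: the sodium enolate of 2 adds 1,4 to enone 1 to give 3 (new C1–C6 bond), proton shuttling by BnOH/BnONa then supplies the methyl ketone enolate, whose carbon C3 attacks one benzyl ester carbonyl (new C2–C3 bond) and expels benzyloxide. The ring closes in a 6-(enolendo)-exo-trig mode, because both enolate carbons (C3 and C4) lie inside the new ring while the attacked ester C=O points outside it, a favoured geometry for six-membered rings. The stereocentres formed at C6 and C1 are not controlled (C6 arises racemic, C1 equilibrates through the enol) and need no control, since both become sp2 in step 2. The step needs conjugate in place of carbonyl addition, which the soft, reversibly adding malonate anion secures, and closure from the methyl group, which is secured because the internal C5 enolate could only give a strained four-membered ring. All equilibria are drained by deprotonation of the acidic beta-tricarbonyl product by the released benzyloxide, so a full equivalent of base is used, and keeping benzyl alcohol as the only alcohol present prevents ester scrambling.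

Step 2
Reactants: 4 racemic benzyl 2,4-dioxo-6-pentylcyclohexane-1-carboxylate
Product: 5 benzyl 2,4-dihydroxy-6-pentylbenzoate
Conditions: Hg(OAc)2 (1.05 equiv), NaOAc (2 equiv), AcOH, 90 °C
Reagents that add atoms: none
Why: Oxidative aromatization of a cyclohexane-1,3-dione with Hg(OAc)2, a known dehydrogenation of dihydroresorcinols: mercuration of the enol at the doubly activated C1, loss of zerovalent mercury and AcOH across C1–C6 and tautomerization should give the resorcylate, with both stereocentres erased and the benzyl ester untouched in buffered AcOH.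

Step 3
Reactants: 6 olivetol (5-pentylbenzene-1,3-diol)
Product: 8 2,4-dihydroxy-6-pentylbenzaldehyde, via [(2,4-dihydroxy-6-pentylphenyl)methylidene]dimethylammonium chloride 7 (not isolated)
Conditions: POCl3 (1.2 equiv), DMF, 0 °C to rt; then H2O, 50 °C
Reagents that add atoms: N,N-dimethylformamide, CN(C)C=O (formyl carbon); water, O (aldehyde oxygen)
Why: Vilsmeier–Haack formylation, in which the chloroiminium ion attacks the ring carbon activated by one para and one ortho hydroxyl (next to the pentyl group) in preference to the carbon flanked by both hydroxyls, as is usual for 5-alkylresorcinols, and water hydrolyses iminium salt 7 to the aldehyde.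

Step 4
Reactants: 8 2,4-dihydroxy-6-pentylbenzaldehyde
Product: 9 2-hydroxy-4-methoxy-6-pentylbenzaldehyde
Conditions: MeI (1.05 equiv), K2CO3 (1.0 equiv), acetone, rt
Reagents that add atoms: iodomethane, CI
Why: Williamson etherification under chelation control: the 2-OH is tied up in a hydrogen bond to the aldehyde and is the weaker acid, so one equivalent of base and MeI should alkylate only the para 4-OH.

Step 5
Reactants: 9 2-hydroxy-4-methoxy-6-pentylbenzaldehyde
Product: 10 2-(benzyloxy)-4-methoxy-6-pentylbenzaldehyde
Conditions: BnBr (1.2 equiv), K2CO3 (1.5 equiv), DMF, 60 °C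
Reagents that add atoms: benzyl bromide, BrCc1ccccc1
Why: Williamson benzylation of the remaining chelated phenol under more forcing conditions, which installs a protecting group that leaves together with the benzyl ester in the last step.

Step 6
Reactants: 10 2-(benzyloxy)-4-methoxy-6-pentylbenzaldehyde
Product: 11 2-(benzyloxy)-4-methoxy-6-pentylbenzoic acid
Conditions: NaClO2 (1.5 equiv), NaH2PO4, 2-methyl-2-butene (10 equiv), t-BuOH/H2O, rt
Reagents that add atoms: sodium chlorite, [Na+].[O-]Cl=O
Why: Pinnick oxidation converts the hindered, electron-rich aryl aldehyde into the acid without touching the benzyl ether, the alkene trapping HOCl before it can chlorinate the ring.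

Step 7
Reactants: 11 2-(benzyloxy)-4-methoxy-6-pentylbenzoic acid; 5 benzyl 2,4-dihydroxy-6-pentylbenzoate
Product: 13 benzyl 4-{[2-(benzyloxy)-4-methoxy-6-pentylbenzoyl]oxy}-2-hydroxy-6-pentylbenzoate, via 2-(benzyloxy)-4-methoxy-6-pentylbenzoic trifluoroacetic anhydride 12 (not isolated)
Conditions: TFAA (2 equiv), toluene, rt; 11 first, then 5
Reagents that add atoms: none
Why: Esterification of a 2,6-disubstituted benzoic acid by the trifluoroacetic mixed-anhydride method: 12 ionizes readily to a hindered acylium donor that should be captured by the free 4-OH of 5, while the 2-OH, hydrogen-bonded to and flanked by the benzyl ester, stays unacylated.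

Step 8
Reactants: 13 benzyl 4-{[2-(benzyloxy)-4-methoxy-6-pentylbenzoyl]oxy}-2-hydroxy-6-pentylbenzoate
Product: 14 benzyl 4-{[2-(benzyloxy)-4-methoxy-6-pentylbenzoyl]oxy}-2-methoxy-6-pentylbenzoate
Conditions: MeI (3 equiv), K2CO3 (2 equiv), DMF, rt to 40 °C
Reagents that add atoms: iodomethane, CI
Why: Williamson methylation of the only free phenol, the chelated 2-OH of ring B; the ring A phenol is masked as its benzyl ether and the depside ester of a 2,6-disubstituted benzoate should resist the mild carbonate base.

Step 9
Reactants: 14 benzyl 4-{[2-(benzyloxy)-4-methoxy-6-pentylbenzoyl]oxy}-2-methoxy-6-pentylbenzoate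
Product: 15 2'-O-methylperlatolic acid (4-[(2-hydroxy-4-methoxy-6-pentylbenzoyl)oxy]-2-methoxy-6-pentylbenzoic acid)
Conditions: H2 (1 atm), 10% Pd/C, EtOAc, rt
Reagents that add atoms: none
Why: Catalytic hydrogenolysis should cleave the benzyl ester and the benzyl aryl ether in one operation at room temperature and leave the depside ester, the methyl ethers and both arenes intact.

Compound list
1 | (E)-non-3-en-2-one | CCCCC/C=C/C(C)=O | starting material
2 | dibenzyl malonate | O=C(CC(=O)OCc1ccccc1)OCc1ccccc1 | starting material
3 | dibenzyl 2-(2-oxononan-4-yl)malonate (racemic Michael adduct, not isolated) | CCCCCC(CC(C)=O)C(C(=O)OCc1ccccc1)C(=O)OCc1ccccc1 | intermediate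
4 | benzyl 2,4-dioxo-6-pentylcyclohexane-1-carboxylate (racemic, keto–enol mixture) | CCCCCC1CC(=O)CC(=O)C1C(=O)OCc1ccccc1 | intermediate
5 | benzyl 2,4-dihydroxy-6-pentylbenzoate | CCCCCc1cc(O)cc(O)c1C(=O)OCc1ccccc1 | intermediate
6 | olivetol (5-pentylbenzene-1,3-diol) | CCCCCc1cc(O)cc(O)c1 | starting material
7 | [(2,4-dihydroxy-6-pentylphenyl)methylidene]dimethylammonium chloride (not isolated) | CCCCCc1cc(O)cc(O)c1C=[N+](C)C.[Cl-] | intermediate
8 | 2,4-dihydroxy-6-pentylbenzaldehyde | CCCCCc1cc(O)cc(O)c1C=O | intermediate
9 | 2-hydroxy-4-methoxy-6-pentylbenzaldehyde | CCCCCc1cc(OC)cc(O)c1C=O | intermediate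
10 | 2-(benzyloxy)-4-methoxy-6-pentylbenzaldehyde | CCCCCc1cc(OC)cc(OCc2ccccc2)c1C=O | intermediate
11 | 2-(benzyloxy)-4-methoxy-6-pentylbenzoic acid | CCCCCc1cc(OC)cc(OCc2ccccc2)c1C(=O)O | intermediate
12 | 2-(benzyloxy)-4-methoxy-6-pentylbenzoic trifluoroacetic anhydride (not isolated) | CCCCCc1cc(OC)cc(OCc2ccccc2)c1C(=O)OC(=O)C(F)(F)F | intermediate
13 | benzyl 4-{[2-(benzyloxy)-4-methoxy-6-pentylbenzoyl]oxy}-2-hydroxy-6-pentylbenzoate | CCCCCc1cc(OC)cc(OCc2ccccc2)c1C(=O)Oc1cc(CCCCC)c(C(=O)OCc2ccccc2)c(O)c1 | intermediate
14 | benzyl 4-{[2-(benzyloxy)-4-methoxy-6-pentylbenzoyl]oxy}-2-methoxy-6-pentylbenzoate | CCCCCc1cc(OC)cc(OCc2ccccc2)c1C(=O)Oc1cc(CCCCC)c(C(=O)OCc2ccccc2)c(OC)c1 | intermediate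
15 | 2'-O-methylperlatolic acid | CCCCCc1cc(OC)cc(O)c1C(=O)Oc1cc(CCCCC)c(C(=O)O)c(OC)c1 | target

Total step count: 9.
Longest linear sequence: 7 steps (steps 3, 4, 5, 6, 7, 8 and 9, from olivetol 6); the ring B branch (steps 1 and 2) joins at step 7.

Steps most likely to fail

Step 1. Moisture could hydrolyse a benzyl ester, after which decarboxylation would follow. The Claisen closure could also stall at the open-chain adduct, or the enone could oligomerize under hot alkoxide. The fallback sets out from 1 and keeps the same two bonds but installs the benzyl ester after ring formation. Enone 1 is condensed with dimethyl malonate and NaOMe in refluxing MeOH, the robust variant in which the sodium enolate of the product should precipitate. This passes through dimethyl 2-(2-oxononan-4-yl)malonate F1 to methyl 2,4-dioxo-6-pentylcyclohexane-1-carboxylate F2. The ester is then exchanged by heating F2 with BnOH in toluene over 4 Å molecular sieves, a thermal beta-keto ester transesterification through the acylketene. The route is rejoined at 4.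

Step 2. The electron-rich resorcylate could be mercurated or oxidized further as it forms, and hot acid could cleave the benzyl beta-keto ester with decarboxylation. The fallback sets out from 4 and dehydrogenates a defined silyl dienol ether instead of the free dione. TMSCl and Et3N in CH2Cl2 should give benzyl 6-pentyl-2,4-bis(trimethylsilyloxy)cyclohexa-1,3-diene-1-carboxylate F3. DDQ in dioxane at rt should then abstract hydride from the bis-silyloxy diene and give benzyl 6-pentyl-2,4-bis(trimethylsilyloxy)benzoate F4. Dilute HCl in THF removes the silyl ethers and the route is rejoined at 5.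

Step 7. O-acylation by the hindered acyl donor may be slow, so that trifluoroacetylation of the phenol, C-acylation of the electron-rich ring B or acid-induced loss of the ring A benzyl ether compete. The fallback sets out from 11 and replaces the acidic acylium chemistry by base-mediated acylation with an isolated acyl chloride. (COCl)2 with catalytic DMF in CH2Cl2 should give 2-(benzyloxy)-4-methoxy-6-pentylbenzoyl chloride F5. F5 is added to 5 with Et3N and catalytic DMAP in CH2Cl2 at 0 °C to rt, where the more acidic, unchelated 4-OH is acylated. The route is rejoined at 13.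

Further compounds
F1 | step 1 | dimethyl 2-(2-oxononan-4-yl)malonate (racemic, not isolated) | CCCCCC(CC(C)=O)C(C(=O)OC)C(=O)OC
F2 | step 1 | methyl 2,4-dioxo-6-pentylcyclohexane-1-carboxylate (racemic) | CCCCCC1CC(=O)CC(=O)C1C(=O)OC
F3 | step 2 | benzyl 6-pentyl-2,4-bis(trimethylsilyloxy)cyclohexa-1,3-diene-1-carboxylate (racemic) | CCCCCC1CC(O[Si](C)(C)C)=CC(O[Si](C)(C)C)=C1C(=O)OCc1ccccc1
F4 | step 2 | benzyl 6-pentyl-2,4-bis(trimethylsilyloxy)benzoate | CCCCCc1cc(O[Si](C)(C)C)cc(O[Si](C)(C)C)c1C(=O)OCc1ccccc1
F5 | step 7 | 2-(benzyloxy)-4-methoxy-6-pentylbenzoyl chloride | CCCCCc1cc(OC)cc(OCc2ccccc2)c1C(=O)Cl
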